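**Retrosynthetic overview**
1. Target ← acetylation of the secondary alcohol ← macrocyclic diene diol; the 14-membered carbocycle is closed last by an intramolecular McMurry coupling (C6=C7) of an enal with an isopropyl ketone.
2. The isopropyl ketone and the tertiary C10–OH ← a γ-lactone opened by iPrLi; the enal ← the allylic acetate of the farnesyl chain.
3. The γ-lactone (temporary) and the THF ring are formed first, together, by an acid-triggered exo epoxide-opening cascade of an (S,S,S,S)-bis-epoxy tert-butyl ester; this sets all four stereocentres.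
4. Bis-epoxide ← double Shi epoxidation of an acyclic triene ester ← (2E,6E)-farnesyl acetate (C15) + tert-butyl acetate (C2); iPrLi supplies the last C3.
5. Ring order: lactone and THF ring (one pot), then the carbocycle.

Assumption: (2E,6E)-farnesyl acetate and the L-fructose-derived Shi ketone (enantiomer of the usual D-fructose catalyst) are purchased. Atom labels C1–C14 follow the target ring as written in its SMILES: C1 = CH(OAc), C4(Me)=C5, C6=C7(iPr), C10 = C(Me)(OH), C11 and C14 = THF carbons.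

**Step 1**
Reactants: 1 (2E,6E)-3,7,11-trimethyldodeca-2,6,10-trien-1-yl acetate
Product: 2 (2E,6E,10E)-12-hydroxy-3,7,11-trimethyldodeca-2,6,10-trien-1-yl acetate
Conditions: SeO2 (0.1 equiv), salicylic acid (0.1 equiv), t-BuOOH (3 equiv), CH2Cl2, 0 °C → rt
Reagents that add atoms: tert-butyl hydroperoxide CC(C)(C)OO (terminal oxidant; oxygen relayed by catalytic selenium dioxide O=[Se]=O)
Why: Catalytic SeO2 allylic oxidation (ene reaction then [2,3]-sigmatropic shift) is selective for the (E)-methyl of the terminal, most electron-rich trisubstituted alkene and gives the (10E)-allylic alcohol.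

**Step 2**
Reactants: 2 (2E,6E,10E)-12-hydroxy-3,7,11-trimethyldodeca-2,6,10-trien-1-yl acetate
Product: 3 (2E,6E,10E)-12-bromo-3,7,11-trimethyldodeca-2,6,10-trien-1-yl acetate
Conditions: CBr4, PPh3, CH2Cl2, 0 °C
Reagents that add atoms: carbon tetrabromide BrC(Br)(Br)Br
Why: Appel reaction, an SN2 displacement of the activated primary allylic hydroxyl by bromide without allylic transposition or loss of alkene geometry.

**Step 3**
Reactants: 3 (2E,6E,10E)-12-bromo-3,7,11-trimethyldodeca-2,6,10-trien-1-yl acetate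
Product: 4 tert-butyl (4E,8E,12E)-14-acetoxy-4,8,12-trimethyltetradeca-4,8,12-trienoate
Conditions: tert-butyl acetate (1.6 equiv), LiN(iPr)2 (1.5 equiv), THF, −78 °C; then 3, DMPU, −78 → −40 °C
Reagents that add atoms: tert-butyl acetate CC(=O)OC(C)(C)C
Why: Ester enolate alkylation: SN2 attack of the lithium enolate on the primary allylic bromide at −78 °C is much faster than Claisen attack on the acetate and adds the two carbons that become C8 and C7.

**Step 4**
Reactants: 4 tert-butyl (4E,8E,12E)-14-acetoxy-4,8,12-trimethyltetradeca-4,8,12-trienoate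
Product: 5 tert-butyl 3-[(2S,3S)-3-(2-{(2S,3S)-3-[(3E)-5-acetoxy-3-methylpent-3-en-1-yl]-2-methyloxiran-2-yl}ethyl)-2-methyloxiran-2-yl]propanoate
Conditions: 1,2:4,5-di-O-isopropylidene-β-L-erythro-2,3-hexodiulo-2,6-pyranose (L-fructose-derived Shi ketone, 0.6 equiv), KHSO5 (as 2KHSO5·KHSO4·K2SO4), K2CO3, Bu4NHSO4 (cat.), MeCN/CH2(OMe)2/aq. Na2B4O7 buffer, pH 10.5, 0 °C
Reagents that add atoms: potassium peroxymonosulfate [K+].[O-]S(=O)(=O)OO
Why: Shi asymmetric epoxidation: the two electron-rich trialkyl (E)-alkenes are epoxidised through the spiro transition state, the L-fructose-derived ketone giving the (S,S)-epoxide at each (the D-fructose ketone gives R,R), while the alkene carrying the allylic acetate is deactivated and untouched.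

**Step 5**
Reactants: 5 tert-butyl 3-[(2S,3S)-3-(2-{(2S,3S)-3-[(3E)-5-acetoxy-3-methylpent-3-en-1-yl]-2-methyloxiran-2-yl}ethyl)-2-methyloxiran-2-yl]propanoate
Product: 7 (2E,6S)-6-hydroxy-3-methyl-6-{(2R,5S)-2-methyl-5-[(2R)-2-methyl-5-oxooxolan-2-yl]oxolan-2-yl}hex-2-en-1-yl acetate, via hydroxy epoxy lactone 6 (not isolated)
Conditions: BF3·OEt2 (0.2 equiv), CH2Cl2, −78 → −20 °C; aq. NaHCO3
Reagents that add atoms: none
Why: Acid-triggered all-exo epoxide-opening cascade: the ester carbonyl opens the nearer epoxide at its tertiary carbon with inversion (5-exo, γ-lactone 6, loss of isobutene) and the freed secondary hydroxyl opens the second epoxide at its tertiary carbon with inversion (5-exo), which gives C10 (R), C11 (S), C14 (R), C1 (S) and a cis-2,5-disubstituted THF ring.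

**Step 6**
Reactants: 7 (2E,6S)-6-hydroxy-3-methyl-6-{(2R,5S)-2-methyl-5-[(2R)-2-methyl-5-oxooxolan-2-yl]oxolan-2-yl}hex-2-en-1-yl acetate
Product: 8 (6R)-6-{(2S,5R)-5-[(1S,4E)-1,6-dihydroxy-4-methylhex-4-en-1-yl]-5-methyloxolan-2-yl}-6-hydroxy-2-methylheptan-3-one
Conditions: iPrLi (4.5 equiv), THF, −78 °C; aq. NH4Cl at −78 °C
Reagents that add atoms: isopropyllithium [Li]C(C)C
Why: Nucleophilic addition of iPrLi to the γ-lactone stops after one addition at −78 °C and on quench gives the γ-hydroxy isopropyl ketone (C7) with the tertiary C10–OH untouched, while excess reagent removes the allylic acetate by acyl substitution.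

**Step 7**
Reactants: 8 (6R)-6-{(2S,5R)-5-[(1S,4E)-1,6-dihydroxy-4-methylhex-4-en-1-yl]-5-methyloxolan-2-yl}-6-hydroxy-2-methylheptan-3-one
Product: 9 (2E,6S)-6-hydroxy-6-{(2R,5S)-5-[(2R)-2-hydroxy-6-methyl-5-oxoheptan-2-yl]-2-methyloxolan-2-yl}-3-methylhex-2-enal
Conditions: MnO2 (activated, 20 equiv), CH2Cl2, rt
Reagents that add atoms: none
Why: MnO2 oxidation is selective for the allylic primary alcohol and gives the (E)-enal without touching the secondary and tertiary alcohols.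

**Step 8**
Reactants: 9 (2E,6S)-6-hydroxy-6-{(2R,5S)-5-[(2R)-2-hydroxy-6-methyl-5-oxoheptan-2-yl]-2-methyloxolan-2-yl}-3-methylhex-2-enal
Product: 10 (2E,6S)-3-methyl-6-{(2R,5S)-2-methyl-5-[(2R)-6-methyl-5-oxo-2-(triethylsilyloxy)heptan-2-yl]oxolan-2-yl}-6-(triethylsilyloxy)hex-2-enal
Conditions: Et3SiOTf (3 equiv), 2,6-lutidine, CH2Cl2, −78 → 0 °C
Reagents that add atoms: triethylsilyl trifluoromethanesulfonate CC[Si](CC)(CC)OS(=O)(=O)C(F)(F)F
Why: Silyl triflate silylation caps the hindered secondary and tertiary hydroxyls under non-enolising conditions so that no free alcohol or γ-hydroxy ketone meets the titanium reagent.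

**Step 9**
Reactants: 10 (2E,6S)-3-methyl-6-{(2R,5S)-2-methyl-5-[(2R)-6-methyl-5-oxo-2-(triethylsilyloxy)heptan-2-yl]oxolan-2-yl}-6-(triethylsilyloxy)hex-2-enal
Product: 11 (1S,2R,5E,7E,11S,12R)-2,8,12-trimethyl-5-(propan-2-yl)-2,11-bis(triethylsilyloxy)-15-oxabicyclo[10.2.1]pentadeca-5,7-diene
Conditions: TiCl4 (10 equiv), Zn (20 equiv), pyridine, DME, reflux; 10 added by syringe pump over 24 h (final 1 mM)
Reagents that add atoms: none
Why: Intramolecular McMurry reductive carbonyl coupling by low-valent titanium under high dilution joins the enal and ketone carbons as C6=C7 and closes the 14-membered ring, with the dienyl carbon C5 trans to the bulkier isopropyl group (6E), the geometry usual for cembrane 1,3-dienes.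

**Step 10**
Reactants: 11 (1S,2R,5E,7E,11S,12R)-2,8,12-trimethyl-5-(propan-2-yl)-2,11-bis(triethylsilyloxy)-15-oxabicyclo[10.2.1]pentadeca-5,7-diene
Product: 12 (1S,2R,5E,7E,11S,12R)-2,8,12-trimethyl-5-(propan-2-yl)-15-oxabicyclo[10.2.1]pentadeca-5,7-diene-2,11-diol
Conditions: Bu4NF, THF, rt → 45 °C
Reagents that add atoms: none
Why: Fluoride-mediated desilylation frees both hydroxyls without affecting the diene or the THF ring.

**Step 11**
Reactants: 12 (1S,2R,5E,7E,11S,12R)-2,8,12-trimethyl-5-(propan-2-yl)-15-oxabicyclo[10.2.1]pentadeca-5,7-diene-2,11-diol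
Product: 13 (1S,2R,5E,7E,11S,12R)-2-hydroxy-2,8,12-trimethyl-5-(propan-2-yl)-15-oxabicyclo[10.2.1]pentadeca-5,7-dien-11-yl acetate
Conditions: Ac2O, pyridine, 4-(dimethylamino)pyridine (cat.), CH2Cl2, rt
Reagents that add atoms: acetic anhydride CC(=O)OC(C)=O
Why: Nucleophile-catalysed acylation acetylates only the secondary C1 hydroxyl, the tertiary C10 alcohol being too hindered to react at room temperature.

**Compound list**
1 | (2E,6E)-3,7,11-trimethyldodeca-2,6,10-trien-1-yl acetate ((E,E)-farnesyl acetate) | CC(=O)OC/C=C(C)/CC/C=C(C)/CCC=C(C)C | starting material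
2 | (2E,6E,10E)-12-hydroxy-3,7,11-trimethyldodeca-2,6,10-trien-1-yl acetate | CC(=O)OC/C=C(C)/CC/C=C(C)/CC/C=C(C)/CO | intermediate
3 | (2E,6E,10E)-12-bromo-3,7,11-trimethyldodeca-2,6,10-trien-1-yl acetate | CC(=O)OC/C=C(C)/CC/C=C(C)/CC/C=C(C)/CBr | intermediate
4 | tert-butyl (4E,8E,12E)-14-acetoxy-4,8,12-trimethyltetradeca-4,8,12-trienoate | CC(=O)OC/C=C(C)/CC/C=C(C)/CC/C=C(C)/CCC(=O)OC(C)(C)C | intermediate
5 | tert-butyl 3-[(2S,3S)-3-(2-{(2S,3S)-3-[(3E)-5-acetoxy-3-methylpent-3-en-1-yl]-2-methyloxiran-2-yl}ethyl)-2-methyloxiran-2-yl]propanoate | CC(=O)OC/C=C(C)/CC[C@@H]1O[C@@]1(C)CC[C@@H]1O[C@@]1(C)CCC(=O)OC(C)(C)C | intermediate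
6 | (2E)-5-[(2S,3S)-3-{(3S)-3-hydroxy-3-[(2R)-2-methyl-5-oxooxolan-2-yl]propyl}-3-methyloxiran-2-yl]-3-methylpent-2-en-1-yl acetate (hydroxy epoxy lactone) | CC(=O)OC/C=C(C)/CC[C@@H]1O[C@@]1(C)CC[C@H](O)[C@@]2(C)CCC(=O)O2 | intermediate (not isolated)
7 | (2E,6S)-6-hydroxy-3-methyl-6-{(2R,5S)-2-methyl-5-[(2R)-2-methyl-5-oxooxolan-2-yl]oxolan-2-yl}hex-2-en-1-yl acetate | CC(=O)OC/C=C(C)/CC[C@H](O)[C@@]1(C)CC[C@H](O1)[C@@]2(C)CCC(=O)O2 | intermediate
8 | (6R)-6-{(2S,5R)-5-[(1S,4E)-1,6-dihydroxy-4-methylhex-4-en-1-yl]-5-methyloxolan-2-yl}-6-hydroxy-2-methylheptan-3-one | OC/C=C(C)/CC[C@H](O)[C@@]1(C)CC[C@H](O1)[C@](C)(O)CCC(=O)C(C)C | intermediate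
9 | (2E,6S)-6-hydroxy-6-{(2R,5S)-5-[(2R)-2-hydroxy-6-methyl-5-oxoheptan-2-yl]-2-methyloxolan-2-yl}-3-methylhex-2-enal | O=C/C=C(C)/CC[C@H](O)[C@@]1(C)CC[C@H](O1)[C@](C)(O)CCC(=O)C(C)C | intermediate
10 | (2E,6S)-3-methyl-6-{(2R,5S)-2-methyl-5-[(2R)-6-methyl-5-oxo-2-(triethylsilyloxy)heptan-2-yl]oxolan-2-yl}-6-(triethylsilyloxy)hex-2-enal | O=C/C=C(C)/CC[C@H](O[Si](CC)(CC)CC)[C@@]1(C)CC[C@H](O1)[C@](C)(O[Si](CC)(CC)CC)CCC(=O)C(C)C | intermediate
11 | (1S,2R,5E,7E,11S,12R)-2,8,12-trimethyl-5-(propan-2-yl)-2,11-bis(triethylsilyloxy)-15-oxabicyclo[10.2.1]pentadeca-5,7-diene | CC[Si](CC)(CC)O[C@H]1CC/C(C)=C/C=C(/C(C)C)CC[C@@](C)(O[Si](CC)(CC)CC)[C@@H]2CC[C@@]1(C)O2 | intermediate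
12 | (1S,2R,5E,7E,11S,12R)-2,8,12-trimethyl-5-(propan-2-yl)-15-oxabicyclo[10.2.1]pentadeca-5,7-diene-2,11-diol | O[C@H]1CC/C(C)=C/C=C(/C(C)C)CC[C@@](C)(O)[C@@H]2CC[C@@]1(C)O2 | intermediate
13 | (1S,2R,5E,7E,11S,12R)-2-hydroxy-2,8,12-trimethyl-5-(propan-2-yl)-15-oxabicyclo[10.2.1]pentadeca-5,7-dien-11-yl acetate (CNP0199953.1) | CC(=O)O[C@H]1CC/C(C)=C/C=C(/C(C)C)CC[C@@](C)(O)[C@@H]2CC[C@@]1(C)O2 | target

**Step count and risks**
Total step count: 11. Longest linear sequence: 11 steps (1 → 13).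

Steps most likely to fail:

Step 5 (cascade). The Lewis acid may give cation–olefin cyclisation, epoxide rearrangement or endo opening instead of the lactone/THF pair. The fallback sets out from 4 and comes back at 7. CF3CO2H in CH2Cl2 at 0 °C removes the tert-butyl group and gives the free acid (4E,8E,12E)-14-acetoxy-4,8,12-trimethyltetradeca-4,8,12-trienoic acid F1. Epoxidation of F1 under the step 4 conditions gives the bis-epoxy acid 3-[(2S,3S)-3-(2-{(2S,3S)-3-[(3E)-5-acetoxy-3-methylpent-3-en-1-yl]-2-methyloxiran-2-yl}ethyl)-2-methyloxiran-2-yl]propanoic acid F2. On acidification to pH 4 the free carboxyl of F2 attacks the tertiary epoxide carbon and gives hydroxy epoxy lactone 6, which is now isolated. Camphor-10-sulfonic acid (0.1 equiv) in CH2Cl2 at 0 °C then closes the THF ring by 5-exo opening at the tertiary carbon and gives 7. This replaces the one-pot Lewis-acid cascade of an ester by a stepwise Brønsted-acid sequence from the free acid.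

Step 6 (iPrLi on the lactone). Enolisation of the lactone or double addition may compete. The fallback sets out from 7 and comes back at 8. MeNH(OMe)·HCl and Me3Al (excess) in CH2Cl2, 0 °C → rt, open the lactone and remove the acetate by aminolysis, giving the Weinreb amide (4R)-4-{(2S,5R)-5-[(1S,4E)-1,6-dihydroxy-4-methylhex-4-en-1-yl]-5-methyloxolan-2-yl}-4-hydroxy-N-methoxy-N-methylpentanamide F3. iPrMgCl (5 equiv) in THF at 0 °C then gives ketone 8; the chelated adduct of the N-methoxy amide cannot add a second time.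

Step 9 (McMurry macrocyclisation). Yield, E/Z control at C6=C7 and the tolerance of the enal are all uncertain. The fallback sets out from 8 and comes back at 12, bypassing steps 7–10 and titanium altogether. CBr4/PPh3 in CH2Cl2 at −30 °C converts only the primary allylic alcohol and gives the allylic bromide (6R)-6-{(2S,5R)-5-[(1S,4E)-6-bromo-1-hydroxy-4-methylhex-4-en-1-yl]-5-methyloxolan-2-yl}-6-hydroxy-2-methylheptan-3-one F4. PBu3 in MeCN gives the phosphonium salt tributyl{(2E,6S)-6-hydroxy-6-[(2R,5S)-5-((2R)-2-hydroxy-6-methyl-5-oxoheptan-2-yl)-2-methyloxolan-2-yl]-3-methylhex-2-en-1-yl}phosphonium bromide F5. KOtBu (4 equiv) in THF/toluene under high dilution, 0 °C → rt, effects an intramolecular Wittig olefination of the isopropyl ketone (the hydroxyls ride along as alkoxides) and gives diol 12 directly.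

**Further compounds**
F1 | step 5 | (4E,8E,12E)-14-acetoxy-4,8,12-trimethyltetradeca-4,8,12-trienoic acid | CC(=O)OC/C=C(C)/CC/C=C(C)/CC/C=C(C)/CCC(=O)O
F2 | step 5 | 3-[(2S,3S)-3-(2-{(2S,3S)-3-[(3E)-5-acetoxy-3-methylpent-3-en-1-yl]-2-methyloxiran-2-yl}ethyl)-2-methyloxiran-2-yl]propanoic acid | CC(=O)OC/C=C(C)/CC[C@@H]1O[C@@]1(C)CC[C@@H]1O[C@@]1(C)CCC(=O)O
F3 | step 6 | (4R)-4-{(2S,5R)-5-[(1S,4E)-1,6-dihydroxy-4-methylhex-4-en-1-yl]-5-methyloxolan-2-yl}-4-hydroxy-N-methoxy-N-methylpentanamide | OC/C=C(C)/CC[C@H](O)[C@@]1(C)CC[C@H](O1)[C@](C)(O)CCC(=O)N(C)OC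
F4 | step 9 | (6R)-6-{(2S,5R)-5-[(1S,4E)-6-bromo-1-hydroxy-4-methylhex-4-en-1-yl]-5-methyloxolan-2-yl}-6-hydroxy-2-methylheptan-3-one | BrC/C=C(C)/CC[C@H](O)[C@@]1(C)CC[C@H](O1)[C@](C)(O)CCC(=O)C(C)C
F5 | step 9 | tributyl{(2E,6S)-6-hydroxy-6-[(2R,5S)-5-((2R)-2-hydroxy-6-methyl-5-oxoheptan-2-yl)-2-methyloxolan-2-yl]-3-methylhex-2-en-1-yl}phosphonium bromide | CCCC[P+](CCCC)(CCCC)C/C=C(C)/CC[C@H](O)[C@@]1(C)CC[C@H](O1)[C@](C)(O)CCC(=O)C(C)C.[Br-]
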